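**Retrosynthetic overview**
1. The palmitate ester is cut last: palmitoyl chloride plus the free 1,3-diol 24, acylated only at the primary OH.
2. The prenyl group is cut back to an aryl bromide (Stille coupling) and the CMe2OH group to a methyl ester plus two MeMgBr.
3. Key C–C bond: stereocentre–CH2OH, made by an auxiliary-controlled titanium-enolate aldol of an indol-3-ylacetyl imide with formaldehyde, which sets the (S) centre.
4. The imide comes from (R)-4-benzyl-oxazolidin-2-one and N-tosyl-5-bromoindole-3-acetic acid; the bromide is carried through because a prenyl alkene would not survive TiCl4/formaldehyde.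
5. No ring is built: the indole is bought intact and the oxazolidinone is only a recoverable auxiliary.

Assumption: 2-(5-bromo-1H-indol-3-yl)acetic acid, (R)-4-benzyl-1,3-oxazolidin-2-one and tributyl(3-methylbut-2-en-1-yl)stannane are taken as catalogue chemicals. "Tosyl" means 4-methylbenzenesulfonyl.

**Route**

Step 1
Reactants: 1 2-(5-bromo-1H-indol-3-yl)acetic acid; 2 methanol
Product: 3 methyl 2-(5-bromo-1H-indol-3-yl)acetate
Conditions: MeOH, H2SO4 (cat.), 65 °C
Reagents that add atoms: methanol (CO)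
Why: Fischer esterification in excess methanol masks the acid so that the indole nitrogen can be protected cleanly in the next step.

Step 2
Reactants: 3 methyl 2-(5-bromo-1H-indol-3-yl)acetate; 4 4-methylbenzenesulfonyl chloride
Product: 5 methyl 2-(5-bromo-1-tosyl-1H-indol-3-yl)acetate
Conditions: NaH (1.1 equiv), THF/DMF, 0 °C; then TsCl, 0 °C to rt
Reagents that add atoms: 4-methylbenzenesulfonyl chloride (Cc1ccc(cc1)S(Cl)(=O)=O)
Why: the indole N–H is the most acidic site, so N-sulfonylation of the sodium indolide is selective, and the sulfonyl group later keeps the indole inert to Lewis acid and electrophiles.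

Step 3
Reactants: 5 methyl 2-(5-bromo-1-tosyl-1H-indol-3-yl)acetate; 6 lithium hydroxide
Product: 7 2-(5-bromo-1-tosyl-1H-indol-3-yl)acetic acid
Conditions: LiOH·H2O (2 equiv), THF/H2O 3:1, 0 °C to rt; then 1 M HCl
Reagents that add atoms: lithium hydroxide ([Li+].[OH-])
Why: saponification of the unhindered methyl ester is fast at room temperature, where the N-tosyl indole is stable to hydroxide.

Step 4
Reactants: 7 2-(5-bromo-1-tosyl-1H-indol-3-yl)acetic acid; 8 (R)-4-benzyl-1,3-oxazolidin-2-one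
Product: 10 (4R)-4-benzyl-3-[2-(5-bromo-1-tosyl-1H-indol-3-yl)acetyl]-1,3-oxazolidin-2-one, via mixed pivalic anhydride 9 (not isolated)
Conditions: t-BuCOCl (1.1 equiv), Et3N (2.5 equiv), THF, –20 °C; then LiCl (1.2 equiv) and 8, –20 °C to rt
Reagents that add atoms: (R)-4-benzyl-1,3-oxazolidin-2-one (O=C1N[C@H](Cc2ccccc2)CO1)
Why: mixed-anhydride N-acylation of the Evans auxiliary under the LiCl/Et3N protocol occurs at the less hindered arylacetyl carbonyl and avoids strong base.

Step 5
Reactants: 10 (4R)-4-benzyl-3-[2-(5-bromo-1-tosyl-1H-indol-3-yl)acetyl]-1,3-oxazolidin-2-one; 11 1,3,5-trioxane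
Product: 13 (4R)-4-benzyl-3-[(2S)-2-(5-bromo-1-tosyl-1H-indol-3-yl)-3-hydroxypropanoyl]-1,3-oxazolidin-2-one, via chlorotitanium Z-enolate 12 (not isolated)
Conditions: TiCl4 (1.05 equiv), i-Pr2NEt (1.15 equiv), CH2Cl2, 0 °C, 1 h; then 11 (1.2 equiv) and TiCl4 (1.05 equiv), 0 °C, 2–3 h; sat. aq. NH4Cl
Reagents that add atoms: 1,3,5-trioxane (C1OCOCO1), the source of formaldehyde (C=O)
Why: in this Evans titanium-enolate aldol addition (asymmetric hydroxymethylation) the chelated Z-enolate is shielded on one face by the auxiliary benzyl group, so TiCl4-activated formaldehyde adds to the open face and sets the (S) centre.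

Step 6
Reactants: 13 (4R)-4-benzyl-3-[(2S)-2-(5-bromo-1-tosyl-1H-indol-3-yl)-3-hydroxypropanoyl]-1,3-oxazolidin-2-one; 14 hydrogen peroxide
Product: 16 (2S)-2-(5-bromo-1-tosyl-1H-indol-3-yl)-3-hydroxypropanoic acid, via peroxy acid 15 (not isolated)
Conditions: LiOH (2 equiv), 30% H2O2 (4 equiv), THF/H2O 3:1, 0 °C; aq. Na2SO3; then 1 M HCl
Reagents that add atoms: hydrogen peroxide (OO)
Why: Evans hydroperoxide cleavage attacks only the exocyclic carbonyl, and the weakly basic hydroperoxide anion at 0 °C does not epimerise or dehydrate the α-aryl-β-hydroxy acyl unit.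

Step 7
Reactants: 16 (2S)-2-(5-bromo-1-tosyl-1H-indol-3-yl)-3-hydroxypropanoic acid; 17 trimethylsilyldiazomethane
Product: 18 methyl (2S)-2-(5-bromo-1-tosyl-1H-indol-3-yl)-3-hydroxypropanoate
Conditions: Me3SiCHN2 (1.2 equiv), toluene/MeOH 4:1, 0 °C to rt
Reagents that add atoms: trimethylsilyldiazomethane (C[Si](C)(C)C=[N+]=[N-])
Why: O-methylation of the acid by the diazoalkane is neutral, so the acidic α-aryl centre and the free primary alcohol are untouched.

Step 8
Reactants: 18 methyl (2S)-2-(5-bromo-1-tosyl-1H-indol-3-yl)-3-hydroxypropanoate; 19 methylmagnesium bromide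
Product: 21 (2S)-2-(5-bromo-1-tosyl-1H-indol-3-yl)-3-methylbutane-1,3-diol, via methyl ketone magnesium alkoxide 20 (not isolated)
Conditions: MeMgBr (5 equiv), THF, –40 to 0 °C; sat. aq. NH4Cl
Reagents that add atoms: methylmagnesium bromide (C[Mg]Br)
Why: double Grignard addition to the ester builds the dimethyl carbinol, and the magnesium alkoxide formed first from the free OH disfavours enolisation and β-elimination, so the stereocentre is kept.

Step 9
Reactants: 21 (2S)-2-(5-bromo-1-tosyl-1H-indol-3-yl)-3-methylbutane-1,3-diol; 22 tributyl(3-methylbut-2-en-1-yl)stannane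
Product: 23 (2S)-3-methyl-2-[5-(3-methylbut-2-en-1-yl)-1-tosyl-1H-indol-3-yl]butane-1,3-diol
Conditions: 22 (1.5 equiv), Pd(PPh3)4 (5 mol %, zerovalent palladium), degassed DMF, 100 °C
Reagents that add atoms: tributyl(3-methylbut-2-en-1-yl)stannane (CCCC[Sn](CCCC)(CCCC)CC=C(C)C)
Why: Stille cross-coupling of the aryl bromide with the prenylstannane is neutral, tolerates the free diol, and couples at the unhindered CH2 terminus to give the linear prenyl arene.

Step 10
Reactants: 23 (2S)-3-methyl-2-[5-(3-methylbut-2-en-1-yl)-1-tosyl-1H-indol-3-yl]butane-1,3-diol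
Product: 24 (2S)-3-methyl-2-[5-(3-methylbut-2-en-1-yl)-1H-indol-3-yl]butane-1,3-diol
Conditions: Mg turnings (10 equiv), MeOH, rt, ultrasound; sat. aq. NH4Cl
Reagents that add atoms: none
Why: single-electron reductive cleavage of the N–S bond by Mg in methanol removes the sulfonyl group without touching the isolated alkene or the tertiary alcohol, and is done before acylation so that no ester is exposed to methoxide.

Step 11
Reactants: 24 (2S)-3-methyl-2-[5-(3-methylbut-2-en-1-yl)-1H-indol-3-yl]butane-1,3-diol; 25 hexadecanoyl chloride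
Product: 26 (2S)-3-hydroxy-3-methyl-2-[5-(3-methylbut-2-en-1-yl)-1H-indol-3-yl]butyl hexadecanoate
Conditions: 25 (1.05 equiv), 2,4,6-collidine (2 equiv), CH2Cl2, –40 to 0 °C
Reagents that add atoms: hexadecanoyl chloride (CCCCCCCCCCCCCCCC(Cl)=O)
Why: chemoselective O-acylation with a weak hindered base esterifies only the primary alcohol, since the tertiary alcohol and the indole N–H do not react with an acid chloride under these conditions.

**Compound list**
1 | 2-(5-bromo-1H-indol-3-yl)acetic acid | OC(=O)Cc1c[nH]c2ccc(Br)cc12 | starting material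
2 | methanol | CO | starting material
3 | methyl 2-(5-bromo-1H-indol-3-yl)acetate | COC(=O)Cc1c[nH]c2ccc(Br)cc12 | intermediate
4 | 4-methylbenzenesulfonyl chloride | Cc1ccc(cc1)S(Cl)(=O)=O | starting material
5 | methyl 2-(5-bromo-1-tosyl-1H-indol-3-yl)acetate | COC(=O)Cc1cn(S(=O)(=O)c2ccc(C)cc2)c2ccc(Br)cc12 | intermediate
6 | lithium hydroxide | [Li+].[OH-] | starting material
7 | 2-(5-bromo-1-tosyl-1H-indol-3-yl)acetic acid | OC(=O)Cc1cn(S(=O)(=O)c2ccc(C)cc2)c2ccc(Br)cc12 | intermediate
8 | (R)-4-benzyl-1,3-oxazolidin-2-one | O=C1N[C@H](Cc2ccccc2)CO1 | starting material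
9 | 2-(5-bromo-1-tosyl-1H-indol-3-yl)acetic 2,2-dimethylpropanoic anhydride (mixed pivalic anhydride) | CC(C)(C)C(=O)OC(=O)Cc1cn(S(=O)(=O)c2ccc(C)cc2)c2ccc(Br)cc12 | intermediate (not isolated)
10 | (4R)-4-benzyl-3-[2-(5-bromo-1-tosyl-1H-indol-3-yl)acetyl]-1,3-oxazolidin-2-one | O=C(Cc1cn(S(=O)(=O)c2ccc(C)cc2)c2ccc(Br)cc12)N1[C@H](Cc2ccccc2)COC1=O | intermediate
11 | 1,3,5-trioxane | C1OCOCO1 | starting material
12 | trichlorotitanium (Z)-enolate of 10 (chelated to the oxazolidinone carbonyl) | Cl[Ti](Cl)(Cl)O/C(N1[C@H](Cc2ccccc2)COC1=O)=C\c1cn(S(=O)(=O)c2ccc(C)cc2)c2ccc(Br)cc12 | intermediate (not isolated)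
13 | (4R)-4-benzyl-3-[(2S)-2-(5-bromo-1-tosyl-1H-indol-3-yl)-3-hydroxypropanoyl]-1,3-oxazolidin-2-one | OC[C@H](c1cn(S(=O)(=O)c2ccc(C)cc2)c2ccc(Br)cc12)C(=O)N1[C@H](Cc2ccccc2)COC1=O | intermediate
14 | hydrogen peroxide | OO | starting material
15 | (2S)-2-(5-bromo-1-tosyl-1H-indol-3-yl)-3-hydroxypropaneperoxoic acid | OC[C@H](c1cn(S(=O)(=O)c2ccc(C)cc2)c2ccc(Br)cc12)C(=O)OO | intermediate (not isolated)
16 | (2S)-2-(5-bromo-1-tosyl-1H-indol-3-yl)-3-hydroxypropanoic acid | OC[C@H](c1cn(S(=O)(=O)c2ccc(C)cc2)c2ccc(Br)cc12)C(O)=O | intermediate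
17 | trimethylsilyldiazomethane | C[Si](C)(C)C=[N+]=[N-] | starting material
18 | methyl (2S)-2-(5-bromo-1-tosyl-1H-indol-3-yl)-3-hydroxypropanoate | OC[C@H](c1cn(S(=O)(=O)c2ccc(C)cc2)c2ccc(Br)cc12)C(=O)OC | intermediate
19 | methylmagnesium bromide | C[Mg]Br | starting material
20 | bromomagnesium alkoxide of (3S)-3-(5-bromo-1-tosyl-1H-indol-3-yl)-4-hydroxybutan-2-one | Br[Mg]OC[C@H](c1cn(S(=O)(=O)c2ccc(C)cc2)c2ccc(Br)cc12)C(C)=O | intermediate (not isolated)
21 | (2S)-2-(5-bromo-1-tosyl-1H-indol-3-yl)-3-methylbutane-1,3-diol | OC[C@H](c1cn(S(=O)(=O)c2ccc(C)cc2)c2ccc(Br)cc12)C(C)(C)O | intermediate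
22 | tributyl(3-methylbut-2-en-1-yl)stannane | CCCC[Sn](CCCC)(CCCC)CC=C(C)C | starting material
23 | (2S)-3-methyl-2-[5-(3-methylbut-2-en-1-yl)-1-tosyl-1H-indol-3-yl]butane-1,3-diol | OC[C@H](c1cn(S(=O)(=O)c2ccc(C)cc2)c2ccc(CC=C(C)C)cc12)C(C)(C)O | intermediate
24 | (2S)-3-methyl-2-[5-(3-methylbut-2-en-1-yl)-1H-indol-3-yl]butane-1,3-diol | OC[C@H](c1c[nH]c2ccc(CC=C(C)C)cc12)C(C)(C)O | intermediate
25 | hexadecanoyl chloride (palmitoyl chloride) | CCCCCCCCCCCCCCCC(Cl)=O | starting material
26 | (2S)-3-hydroxy-3-methyl-2-[5-(3-methylbut-2-en-1-yl)-1H-indol-3-yl]butyl hexadecanoate | CCCCCCCCCCCCCCCC(=O)OC[C@H](c1c[nH]c2ccc(CC=C(C)C)cc12)C(C)(C)O | target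

**Totals**
Total step count: 11. Longest linear sequence: 11 steps (1 to 26).

**Steps most likely to fail, with fallbacks**

Step 5 (titanium-enolate aldol with formaldehyde). The risks are oligomeric formals, over-hydroxymethylation, or a sluggish aryl-stabilised enolate. The fallback sets out from 10 and comes back at 13. Imide 10 is deprotonated with NaN(SiMe3)2 in THF at –78 °C and the sodium Z-enolate is alkylated with benzyl chloromethyl ether, with the same facial bias, to give (4R)-4-benzyl-3-[(2S)-3-(benzyloxy)-2-(5-bromo-1-tosyl-1H-indol-3-yl)propanoyl]-1,3-oxazolidin-2-one F1. The benzyl ether is then cleaved with BCl3 in CH2Cl2 at –78 °C, which leaves the aryl bromide, the sulfonamide and the imide alone, to give 13.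

Step 8 (double Grignard addition). The risks are enolisation of the α-aryl ester or of ketone 20, leading to loss of configuration, retro-aldol loss of formaldehyde, or dehydration. The fallback sets out from 18 and comes back at 21. The primary alcohol is silylated (TBSCl, imidazole, DMF) to give methyl (2S)-2-(5-bromo-1-tosyl-1H-indol-3-yl)-3-[(tert-butyldimethylsilyl)oxy]propanoate F2. The weakly basic organocerium reagent MeCeCl2 (from MeLi and anhydrous CeCl3, THF, –78 °C) is added twice to the ester to give (3S)-3-(5-bromo-1-tosyl-1H-indol-3-yl)-4-[(tert-butyldimethylsilyl)oxy]-2-methylbutan-2-ol F3. Desilylation with Bu4NF/AcOH in THF at 0 °C gives 21.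

Step 9 (Stille prenylation). The risks are partial coupling at the tertiary terminus (reverse-prenyl isomer) or protodebromination. The fallback sets out from 21 and comes back at 23. Stille coupling with allyltributylstannane (Pd(PPh3)4, DMF, 90 °C), which has no regiochemical ambiguity, gives (2S)-3-methyl-2-[5-(prop-2-en-1-yl)-1-tosyl-1H-indol-3-yl]butane-1,3-diol F4. Cross-metathesis with excess 2-methylbut-2-ene (second-generation Grubbs catalyst RuCl2(=CHPh)(PCy3)(H2IMes), CH2Cl2, 40 °C) turns the allyl group into the prenyl group and gives 23.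

**Further compounds**
F1 | step 5 | (4R)-4-benzyl-3-[(2S)-3-(benzyloxy)-2-(5-bromo-1-tosyl-1H-indol-3-yl)propanoyl]-1,3-oxazolidin-2-one | c1ccccc1COC[C@H](c1cn(S(=O)(=O)c2ccc(C)cc2)c2ccc(Br)cc12)C(=O)N1[C@H](Cc2ccccc2)COC1=O
F2 | step 8 | methyl (2S)-2-(5-bromo-1-tosyl-1H-indol-3-yl)-3-[(tert-butyldimethylsilyl)oxy]propanoate | CC(C)(C)[Si](C)(C)OC[C@H](c1cn(S(=O)(=O)c2ccc(C)cc2)c2ccc(Br)cc12)C(=O)OC
F3 | step 8 | (3S)-3-(5-bromo-1-tosyl-1H-indol-3-yl)-4-[(tert-butyldimethylsilyl)oxy]-2-methylbutan-2-ol | CC(C)(C)[Si](C)(C)OC[C@H](c1cn(S(=O)(=O)c2ccc(C)cc2)c2ccc(Br)cc12)C(C)(C)O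
F4 | step 9 | (2S)-3-methyl-2-[5-(prop-2-en-1-yl)-1-tosyl-1H-indol-3-yl]butane-1,3-diol | OC[C@H](c1cn(S(=O)(=O)c2ccc(C)cc2)c2ccc(CC=C)cc12)C(C)(C)O
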